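A direct plan would build both flavan units from open-chain pieces: the racemic aryl vinyl carbinol A1 would be resolved by Sharpless epoxidation, elaborated by two Mitsunobu etherifications and a chalcone epoxidation to the bis-epoxide A2, and both pyran rings would close in one epoxide–arene Friedel–Crafts cascade; deallylation to triol A3, double galloylation and hydrogenolysis would follow.
Its weakest points would be:
(a) the kinetic resolution of A1 – half the material would be lost at the start of a linear run of about ten steps that only rebuilds stereocentres that can be bought;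
(b) the double cyclization of A2 on the most advanced material – the benzylic oxirane would ionize (C4 configuration at risk, ketone by hydride shift) and the terminal oxirane could close 5-exo or 6-endo, without close precedent;
(c) the galloylation of A3 – the lower C3–OH would have to be told from the upper C3–OH by sterics alone.

New plan: the retrosynthesis cuts only the interflavan bond C4(upper)–C6(lower) and the two galloyl ester C–O bonds.
No ring is closed: rings A, C, B come with (−)-epicatechin and rings D, F, E with (−)-epigallocatechin, so all C2/C3 stereocentres are bought and the dimeric core arises last, in one union.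
Enabling feature: upper C4 is benzylic to the 5,7-dioxygenated ring A and adjacent to C3–O, so it ionizes and is attacked anti to C3–O (4β); ring D has only two CH carbons, C6 and C8, so a bromine cap on C8 leaves C6.
Both gallates go on the lower monomer while its C3–OH and 3'-OH are the only free hydroxyls, and the upper C3–O stays benzylated to the end: no resolution, no cascade, no late choice between two C3–OH groups.

Key step: step 8

Assumption: (−)-epicatechin and (−)-epigallocatechin are taken as commercial, enantiopure (2R,3R) materials; ring letters follow the usual flavan convention (upper unit A/C/B, lower unit D/F/E).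

Step 1
Reactants: 1 (−)-epicatechin
Product: 2 3,5,7,3',4'-penta-O-benzyl-(−)-epicatechin
Conditions: NaH (6 equiv), BnBr (5.5 equiv), DMF, 0 °C → rt
Reagents that add atoms: benzyl bromide, BrCc1ccccc1
Why: Williamson etherification of the four phenoxides and the C3 alkoxide caps every hydroxyl of the upper unit as a hydrogenolysable benzyl ether, so the upper C3–O can never be acylated later; no stereocentre is touched.

Step 2
Reactants: 2 3,5,7,3',4'-penta-O-benzyl-(−)-epicatechin
Product: 3 8-bromo-3,5,7,3',4'-penta-O-benzylepicatechin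
Conditions: NBS (1.05 equiv), CH2Cl2, −40 → 0 °C
Reagents that add atoms: N-bromosuccinimide, O=C1CCC(=O)N1Br
Why: Electrophilic aromatic bromination of the phloroglucinol-type ring A should go to C8 (flanked by O1 and one benzyloxy group, whereas C6 lies between two), the usual site in benzylated flavan-3-ols, and the bromine then keeps the most nucleophilic carbon of the electrophile from reacting in step 8.

Step 3
Reactants: 3 8-bromo-3,5,7,3',4'-penta-O-benzylepicatechin
Product: 5 8-bromo-4β-(2-ethoxyethoxy)-3,5,7,3',4'-penta-O-benzylepicatechin, via flavan-4-ylium hydroquinonate ion pair 4 (not isolated)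
Conditions: DDQ (2 equiv), 2-ethoxyethanol (5 equiv), CH2Cl2, rt
Reagents that add atoms: 2-ethoxyethanol, CCOCCO
Why: DDQ benzylic oxidation, in which hydride transfer from C4 to the quinone gives the ion pair 4 (C4 cation stabilised by O1 and the 5- and 7-benzyloxy groups, counter-ion the monoanion of the reduced quinone) that the alcohol should trap anti to the pseudoaxial C3–OBn (4β ether), the phenolate taking up the proton; the C4 configuration is immaterial because step 8 ionises it again.

Step 4
Reactants: 6 (−)-epigallocatechin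
Product: 9 5,7-di-O-benzyl-(−)-epigallocatechin, via ring E borate 7 (not isolated), via dibenzylated ring E borate 8 (not isolated)
Conditions: Na2B4O7·10H2O (4 equiv), DMF/H2O, rt, argon; then BnBr (2.2 equiv), rt; aq. citric acid work-up
Reagents that add atoms: benzyl bromide, BrCc1ccccc1
Why: Borate masking of a vicinal polyphenol during Williamson etherification: ring E is held as the anionic cyclic borate 7, whose remaining hydroxyl should not ionise at pH 9, so only the ring D phenols at C5 and C7 are benzylated (borate 8) and the borate falls off on acidic work-up; the C3 alcohol is not ionised and no stereocentre is involved.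

Step 5
Reactants: 9 5,7-di-O-benzyl-(−)-epigallocatechin
Product: 10 5,7-di-O-benzyl-4',5'-O-(diphenylmethylene)-(−)-epigallocatechin
Conditions: Ph2CCl2 (1.3 equiv), K2CO3 (3 equiv), MeCN, rt, argon
Reagents that add atoms: dichlorodiphenylmethane, ClC(Cl)(c1ccccc1)c1ccccc1
Why: Ketalisation by double O-alkylation with the gem-dichloride can only span two adjacent oxygens of ring E (five-membered benzodioxole), so exactly one outer hydroxyl, 3'-OH (equivalent to 5'-OH by rotation of ring E), stays free beside the C3–OH.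

Step 6
Reactants: 10 5,7-di-O-benzyl-4',5'-O-(diphenylmethylene)-(−)-epigallocatechin; 11 3,4,5-tris(benzyloxy)benzoic acid (2.6 equiv)
Product: 12 5,7-di-O-benzyl-4',5'-O-(diphenylmethylene)epigallocatechin 3,3'-bis-O-[3,4,5-tris(benzyloxy)benzoate]
Conditions: DCC (2.8 equiv), DMAP (0.4 equiv), CH2Cl2, 0 °C → rt
Reagents that add atoms: none
Why: Steglich esterification of the only two free hydroxyls (C3–OH and 3'-OH) is exhaustive and so needs no selectivity, and it forms the acyl–O bonds without touching C3.

Step 7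
Reactants: 12 5,7-di-O-benzyl-4',5'-O-(diphenylmethylene)epigallocatechin 3,3'-bis-O-[3,4,5-tris(benzyloxy)benzoate]
Product: 13 8-bromo derivative of 12
Conditions: NBS (1.05 equiv), CH2Cl2, −40 → 0 °C
Reagents that add atoms: N-bromosuccinimide, O=C1CCC(=O)N1Br
Why: Electrophilic aromatic bromination as in step 2: ring D is by far the most electron-rich ring (ring E and the galloyl rings carry ester groups) and should be brominated at C8, leaving C6 as its only aromatic CH.

Step 8
Reactants: 5 8-bromo-4β-(2-ethoxyethoxy)-3,5,7,3',4'-penta-O-benzylepicatechin; 13 8-bromo derivative of 12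
Product: 15 fully protected 8,8-dibromo epicatechin-(4β→6)-epigallocatechin digallate, via flavan-4-ylium triflate 14 (not isolated)
Conditions: 13 (2 equiv), Me3SiOTf (0.3 equiv), CH2Cl2, −40 °C, 5 added over 2 h; then Et3N
Reagents that add atoms: none
Why: Me3SiOTf silylates the C4 acetal oxygen of 5 and ionises it to the benzylic cation, present as its triflate 14, which is attacked by C6 of ring D of 13 in an intermolecular Friedel–Crafts alkylation, and loss of the C6 proton restores ring D and returns the silyl triflate. The closest known reaction type is the Lewis-acid-promoted flavan-4-yl arylation used to join flavan-3-ol units, including halogen-capped nucleophiles that are forced to react at C6. No ring is closed; the step forms the single bond C4(upper)–C6(lower). The new stereocentre C4 is set by the substrate: in the half-chair cation the 2-aryl group is pseudoequatorial and C3–OBn pseudoaxial on the α face, so the arene should enter on the β face, anti to C3–O (3,4-trans, 4β), and since both C4 epimers of 5 give the same cation the step is stereoconvergent. The selectivity needed is C6 against C8 of ring D and cross- against self-coupling: bromine at C8 of 13 removes the only other CH of ring D, bromine at C8 of 5 blocks the most nucleophilic carbon of the electrophile, and excess (recoverable) 13 with slow addition of 5 keeps the remaining C6–H of ring A from competing.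

Step 9
Reactants: 15 fully protected 8,8-dibromo epicatechin-(4β→6)-epigallocatechin digallate
Product: 16 (−)-epicatechin-(4β→6)-(−)-epigallocatechin 3,3'-di-O-gallate (CNP0237700.1)
Conditions: H2 (1 atm), Pd(OH)2/C, NaOAc (3 equiv), THF/MeOH/H2O, rt
Reagents that add atoms: none
Why: Catalytic hydrogenolysis should remove the thirteen benzyl ethers, the diphenylmethylene ketal (as diphenylmethane) and both aryl C–Br caps (hydrodehalogenation) in one operation, while NaOAc buffers the HBr so that the acid-labile interflavan bond and the two gallate esters survive; no stereocentre is touched.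

**Compound list**

1 | (−)-epicatechin, (2R,3R)-2-(3,4-dihydroxyphenyl)chromane-3,5,7-triol | C1c2c(O)cc(O)cc2O[C@H](c2ccc(O)c(O)c2)[C@@H]1O | starting material
2 | 3,5,7,3',4'-penta-O-benzyl-(−)-epicatechin (2R,3R) | C1c2c(OCc3ccccc3)cc(OCc3ccccc3)cc2O[C@H](c2ccc(OCc3ccccc3)c(OCc3ccccc3)c2)[C@@H]1OCc1ccccc1 | intermediate
3 | 8-bromo-3,5,7,3',4'-penta-O-benzylepicatechin (2R,3R) | C1c2c(OCc3ccccc3)cc(OCc3ccccc3)c(Br)c2O[C@H](c2ccc(OCc3ccccc3)c(OCc3ccccc3)c2)[C@@H]1OCc1ccccc1 | intermediate
4 | flavan-4-ylium ion pair from 3 and DDQ: C4 carbocation of 3 (C2 and C3 as in 3) with 2,3-dichloro-5,6-dicyano-4-hydroxyphenolate as counter-ion | [CH+]1c2c(OCc3ccccc3)cc(OCc3ccccc3)c(Br)c2O[C@H](c2ccc(OCc3ccccc3)c(OCc3ccccc3)c2)[C@@H]1OCc1ccccc1.[O-]c1c(Cl)c(Cl)c(O)c(C#N)c1C#N | intermediate (not isolated)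
5 | 8-bromo-4β-(2-ethoxyethoxy)-3,5,7,3',4'-penta-O-benzylepicatechin (2R,3R,4S; 4-O trans to 3-O) | CCOCCO[C@H]1c2c(OCc3ccccc3)cc(OCc3ccccc3)c(Br)c2O[C@H](c2ccc(OCc3ccccc3)c(OCc3ccccc3)c2)[C@@H]1OCc1ccccc1 | intermediate
6 | (−)-epigallocatechin, (2R,3R)-2-(3,4,5-trihydroxyphenyl)chromane-3,5,7-triol | Oc1cc(cc(O)c1O)[C@H]1Oc2cc(O)cc(O)c2C[C@H]1O | starting material
7 | sodium dihydroxyborate of 6, cyclic on two adjacent ring E oxygens | [Na+].O[B-]1(O)Oc2cc(cc(O)c2O1)[C@H]1Oc2cc(O)cc(O)c2C[C@H]1O | intermediate (not isolated)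
8 | sodium dihydroxyborate of 9, cyclic on two adjacent ring E oxygens | [Na+].O[B-]1(O)Oc2cc(cc(O)c2O1)[C@H]1Oc2cc(OCc3ccccc3)cc(OCc3ccccc3)c2C[C@H]1O | intermediate (not isolated)
9 | 5,7-di-O-benzyl-(−)-epigallocatechin (2R,3R) | Oc1cc(cc(O)c1O)[C@H]1Oc2cc(OCc3ccccc3)cc(OCc3ccccc3)c2C[C@H]1O | intermediate
10 | 5,7-di-O-benzyl-4',5'-O-(diphenylmethylene)-(−)-epigallocatechin (2R,3R; C3–OH and 3'-OH free) | Oc1cc(cc2OC(c3ccccc3)(c3ccccc3)Oc12)[C@H]1Oc2cc(OCc3ccccc3)cc(OCc3ccccc3)c2C[C@H]1O | intermediate
11 | 3,4,5-tris(benzyloxy)benzoic acid | OC(=O)c1cc(OCc2ccccc2)c(OCc2ccccc2)c(OCc2ccccc2)c1 | starting material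
12 | 5,7-di-O-benzyl-4',5'-O-(diphenylmethylene)epigallocatechin 3,3'-bis-O-[3,4,5-tris(benzyloxy)benzoate] (2R,3R) | O=C(Oc1cc([C@H]2Oc3cc(OCc4ccccc4)cc(OCc4ccccc4)c3C[C@H]2OC(=O)c2cc(OCc3ccccc3)c(OCc3ccccc3)c(OCc3ccccc3)c2)cc2OC(c3ccccc3)(c3ccccc3)Oc12)c1cc(OCc2ccccc2)c(OCc2ccccc2)c(OCc2ccccc2)c1 | intermediate
13 | 8-bromo derivative of 12 (bromine on ring D between O1 and the 7-benzyloxy group) | O=C(Oc1cc([C@H]2Oc3c(Br)c(OCc4ccccc4)cc(OCc4ccccc4)c3C[C@H]2OC(=O)c2cc(OCc3ccccc3)c(OCc3ccccc3)c(OCc3ccccc3)c2)cc2OC(c3ccccc3)(c3ccccc3)Oc12)c1cc(OCc2ccccc2)c(OCc2ccccc2)c(OCc2ccccc2)c1 | intermediate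
14 | flavan-4-ylium triflate from 5: C4 carbocation of 3 (C2 and C3 as in 3) with trifluoromethanesulfonate as counter-ion | [CH+]1c2c(OCc3ccccc3)cc(OCc3ccccc3)c(Br)c2O[C@H](c2ccc(OCc3ccccc3)c(OCc3ccccc3)c2)[C@@H]1OCc1ccccc1.[O-]S(=O)(=O)C(F)(F)F | intermediate (not isolated)
15 | fully protected dimer: 8-bromo-penta-O-benzylepicatechin joined 4β→6 to 13 (upper C2, C3 as in epicatechin, C4-aryl trans to C3–O; lower C2, C3 as in epigallocatechin) | O=C(Oc1cc([C@H]2Oc3c(Br)c(OCc6ccccc6)c([C@H]4c5c(OCc6ccccc6)cc(OCc6ccccc6)c(Br)c5O[C@H](c5ccc(OCc6ccccc6)c(OCc6ccccc6)c5)[C@@H]4OCc4ccccc4)c(OCc6ccccc6)c3C[C@H]2OC(=O)c2cc(OCc6ccccc6)c(OCc6ccccc6)c(OCc6ccccc6)c2)cc2OC(c3ccccc3)(c3ccccc3)Oc12)c1cc(OCc6ccccc6)c(OCc6ccccc6)c(OCc6ccccc6)c1 | intermediate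
16 | (−)-epicatechin-(4β→6)-(−)-epigallocatechin 3,3'-di-O-gallate (gallates on C3–O and ring E 3'-O of the lower unit); upper 2R,3R,4S, lower 2R,3R | O=C(Oc1cc([C@H]2Oc3cc(O)c([C@H]4c5c(O)cc(O)cc5O[C@H](c5ccc(O)c(O)c5)[C@@H]4O)c(O)c3C[C@H]2OC(=O)c2cc(O)c(O)c(O)c2)cc(O)c1O)c1cc(O)c(O)c(O)c1 | target

Total steps: 9. Longest linear sequence: 6 (steps 4–9, from (−)-epigallocatechin).

Steps most likely to fail

1. Step 8. The C6 position of 13 is flanked by two benzyloxy groups and deactivated by the bromine, so the cation of 14 may instead be consumed by ring A of a second molecule of 5 or of product 15 (self-condensation, over-coupling), or lost by elimination to the flav-3-ene. The fallback changes how cross-selectivity is obtained: instead of stoichiometry and addition rate, the electrophile is made unable to act as a nucleophile. It sets out from 5: a second bromination (NBS, CH2Cl2, rt) at C6 should give the 6,8-dibromo acetal F1, which has no aromatic CH on ring A and can be used in excess under stronger activation (BF3·OEt2, CH2Cl2, −20 °C) with 13 to give the tribromo protected dimer F2. Hydrogenolysis of F2 under the conditions of step 9 comes back to the route at 16.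

2. Step 4. Masking of ring E by borate may be incomplete, so the pyrogallol oxygens are benzylated as well, or the pyrogallol autoxidises in the basic aqueous medium. The fallback replaces complexation by an acidity difference and sets out from 6: ketalisation first (Ph2CCl2, K2CO3, MeCN) would give 4',5'-O-(diphenylmethylene)epigallocatechin F3. Exhaustive bromination of ring D (NBS, 2 equiv, THF, −78 °C) would give the 6,8-dibromide F4, in which the ortho-bromines lower the pKa of the C5 and C7 phenols by about two units. Benzylation with the weak base KHCO3 (BnBr, DMF) should then touch only these two phenols and give the 5,7-di-O-benzyl-6,8-dibromide F5. Radical debromination (Bu3SnH, AIBN, toluene, 80 °C) comes back to the route at 10.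

3. Step 9. The HBr set free by hydrodebromination may acidify the medium (cleavage of the interflavan bond), bromide may poison the catalyst (incomplete debenzylation), or over-buffering may cause acyl migration from 3'-O to 4'-O. The fallback separates the two reductions and sets out from 15: radical debromination (Bu3SnH, AIBN, toluene, 80 °C; benzyl ethers, esters and ketal inert) would give the bromine-free protected dimer F6. Hydrogenolysis of F6 without additive (H2, Pd(OH)2/C, THF/MeOH) comes back to the route at 16.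

Further compounds

F1 | step 8 | 6,8-dibromo-4β-(2-ethoxyethoxy)-3,5,7,3',4'-penta-O-benzylepicatechin | CCOCCO[C@H]1c2c(OCc3ccccc3)c(Br)c(OCc3ccccc3)c(Br)c2O[C@H](c2ccc(OCc3ccccc3)c(OCc3ccccc3)c2)[C@@H]1OCc1ccccc1
F2 | step 8 | tribromo protected dimer (15 with a further bromine at C6 of ring A) | O=C(Oc1cc([C@H]2Oc3c(Br)c(OCc6ccccc6)c([C@H]4c5c(OCc6ccccc6)c(Br)c(OCc6ccccc6)c(Br)c5O[C@H](c5ccc(OCc6ccccc6)c(OCc6ccccc6)c5)[C@@H]4OCc4ccccc4)c(OCc6ccccc6)c3C[C@H]2OC(=O)c2cc(OCc6ccccc6)c(OCc6ccccc6)c(OCc6ccccc6)c2)cc2OC(c3ccccc3)(c3ccccc3)Oc12)c1cc(OCc6ccccc6)c(OCc6ccccc6)c(OCc6ccccc6)c1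
F3 | step 4 | 4',5'-O-(diphenylmethylene)-(−)-epigallocatechin | Oc1cc(cc2OC(c3ccccc3)(c3ccccc3)Oc12)[C@H]1Oc2cc(O)cc(O)c2C[C@H]1O
F4 | step 4 | 6,8-dibromo-4',5'-O-(diphenylmethylene)epigallocatechin | Oc1cc(cc2OC(c3ccccc3)(c3ccccc3)Oc12)[C@H]1Oc2c(Br)c(O)c(Br)c(O)c2C[C@H]1O
F5 | step 4 | 5,7-di-O-benzyl-6,8-dibromo-4',5'-O-(diphenylmethylene)epigallocatechin | Oc1cc(cc2OC(c3ccccc3)(c3ccccc3)Oc12)[C@H]1Oc2c(Br)c(OCc3ccccc3)c(Br)c(OCc3ccccc3)c2C[C@H]1O
F6 | step 9 | bromine-free protected dimer (15 with H at both C8 positions) | O=C(Oc1cc([C@H]2Oc3cc(OCc6ccccc6)c([C@H]4c5c(OCc6ccccc6)cc(OCc6ccccc6)cc5O[C@H](c5ccc(OCc6ccccc6)c(OCc6ccccc6)c5)[C@@H]4OCc4ccccc4)c(OCc6ccccc6)c3C[C@H]2OC(=O)c2cc(OCc6ccccc6)c(OCc6ccccc6)c(OCc6ccccc6)c2)cc2OC(c3ccccc3)(c3ccccc3)Oc12)c1cc(OCc6ccccc6)c(OCc6ccccc6)c(OCc6ccccc6)c1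
A1 | direct plan | rac-1-[7-(allyloxy)-2,2-diphenyl-1,3-benzodioxol-5-yl]prop-2-en-1-ol | OC(C=C)c1cc(OCC=C)c2OC(c3ccccc3)(c3ccccc3)Oc2c1
A2 | direct plan | bis-epoxide diaryl ether (open-chain precursor of both pyran rings) | C(c1ccccc1)Oc1cc(OCc2ccccc2)cc(O[C@H](c2ccc(OCc3ccccc3)c(OCc3ccccc3)c2)[C@@H]2O[C@H]2c2c(OCc3ccccc3)cc(O[C@H](c3cc(OCC=C)c4OC(c5ccccc5)(c5ccccc5)Oc4c3)[C@H]3CO3)cc2OCc2ccccc2)c1
A3 | direct plan | benzyl- and ketal-protected dimer triol (both C3–OH and ring E 3'-OH free) | Oc1cc([C@H]2Oc3cc(OCc6ccccc6)c([C@H]4c5c(OCc6ccccc6)cc(OCc6ccccc6)cc5O[C@H](c5ccc(OCc6ccccc6)c(OCc6ccccc6)c5)[C@@H]4O)c(OCc6ccccc6)c3C[C@H]2O)cc2OC(c3ccccc3)(c3ccccc3)Oc12
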